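The lactone oxygen O1 of the dihydrocoumarin sits between the C2 carbonyl and the aromatic carbon C8a. Deleting it joins C2 to C8a and leaves a five-membered aryl ketone, a 3-phenylindan-1-one, in which the C4 stereocentre is already in place. The route builds (S)-4,6-dimethoxy-3-phenylindan-1-one by catalytic asymmetric hydroacylation. A peracid then inserts O1 with migration of the aryl carbon, forming O1–C2 and O1–C8a and expanding the carbocycle to the six-membered lactone in one operation. Both methoxy groups of the precursor are meta to the ketone. C8 acylation and demethylation finish the synthesis.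

Key step: step 3

Remark on regiochemistry: Friedel–Crafts closure of a 3-(3,5-dimethoxyphenyl)-3-phenylpropanoic acid would give the 5,7-dimethoxyindanone and, after oxygen insertion, a 6,8-dioxygenated lactone. The 4,6-dimethoxy pattern needed here has its ketone carbon meta to both ethers, which an acylium closure cannot reach in competition with the phenyl ring. The aryl–carbonyl bond is therefore brought in with the starting aldehyde, and the five-membered ring is closed at C1–C2.

Remark on assumptions: 1, 2 and 7 are taken as catalogue compounds. The sense of induction in step 2 cannot be assigned with confidence for this substitution pattern, so the BINAP antipode that delivers (S)-4 is fixed by one calibration run (both antipodes are commercial).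

Step 1
Reactants: 1 2-bromo-3,5-dimethoxybenzaldehyde; 2 4,4,5,5-tetramethyl-2-(1-phenylvinyl)-1,3,2-dioxaborolane (1-phenylvinylboronic acid pinacol ester)
Product: 3 3,5-dimethoxy-2-(1-phenylvinyl)benzaldehyde
Conditions: Pd(OAc)2 (3 mol %), SPhos (6 mol %), K3PO4 (3 equiv), toluene/H2O 10:1, 80 °C
Reagents that add atoms: none
Why: Suzuki–Miyaura cross-coupling; a bulky biarylphosphine ligand is the standard answer to a doubly ortho-substituted aryl bromide and an α-substituted alkenylboronate, and the non-enolisable aldehyde and the ethers are inert to aqueous phosphate.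

Step 2
Reactants: 3 3,5-dimethoxy-2-(1-phenylvinyl)benzaldehyde
Product: 4 (S)-4,6-dimethoxy-3-phenylindan-1-one
Conditions: [Rh(nbd)((S)-BINAP)]BF4 (5 mol %, H2-activated, then purged), CH2Cl2, rt, degassed
Reagents that add atoms: none
Why: Rh(I)-catalysed enantioselective intramolecular alkene hydroacylation of a 2-(1-arylvinyl)benzaldehyde: aldehyde C–H oxidative addition, hydride transfer to the internal alkene carbon and C1–C2 reductive elimination should give the indanone with every atom retained, and C3 is set under catalyst control when the Rh–H adds to one face of the 1,1-disubstituted alkene inside the C2-symmetric bisphosphine pocket.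

Step 3
Reactants: 4 (S)-4,6-dimethoxy-3-phenylindan-1-one
Product: 6 (S)-5,7-dimethoxy-4-phenylchroman-2-one, via Criegee peroxyhemiketal 5 (not isolated)
Conditions: mCPBA (2 equiv), TsOH·H2O (10 mol %), CH2Cl2, 0 °C → rt, dark
Reagents that add atoms: mCPBA (3-chloroperoxybenzoic acid), OOC(=O)c1cccc(Cl)c1
Why: Baeyer–Villiger oxidation: acid-assisted addition of the peracid to C1 gives peroxyhemiketal 5, and the aromatic carbon C7a shifts from C1 to the proximal peroxide oxygen as 3-chlorobenzoate departs, so that this oxygen becomes O1, bonded to C2 (old C1) and to C8a (old C7a). The closest known reaction type is the peracid ring expansion of 3-aryl-1-indanones to 4-aryl-3,4-dihydrocoumarins. The six-membered lactone arises not by a cyclisation but by ring expansion of the five-membered ketone through this 1,2-shift, which adds one atom to the existing ring. No stereocentre is created, and C4 (old C3) is β to the carbonyl and not involved, so the configuration from step 2 should be carried through unchanged. The step needs aryl and not methylene migration, which the higher migratory aptitude of an sp2 aryl carbon over a primary alkyl carbon should secure even with two meta ether groups. It also needs the dialkoxy ring to survive the oxidant, which the acyl (later acyloxy) substituent on that ring, the limited peracid charge and the absence of any second ketone should secure.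

Step 4
Reactants: 6 (S)-5,7-dimethoxy-4-phenylchroman-2-one; 7 3-phenylpropanoyl chloride
Product: 8 (S)-5,7-dimethoxy-4-phenyl-8-(3-phenylpropanoyl)chroman-2-one
Conditions: TiCl4 (2 equiv), CH2Cl2, −10 °C → rt
Reagents that add atoms: none
Why: Friedel–Crafts acylation; C8 is para to the C5 ether, ortho to the C7 ether and flanked on its other side only by the tied-back ring oxygen, whereas C6 lies between two methoxy groups of which the C5 one is buttressed by the C4 substituent, so attack at C8 should dominate, and TiCl4 at low temperature should leave ethers and lactone intact while the doubly activated ring outruns cyclisation of the acylium ion onto its own phenyl group.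

Step 5
Reactants: 8 (S)-5,7-dimethoxy-4-phenyl-8-(3-phenylpropanoyl)chroman-2-one
Product: 10 (S)-5,7-dihydroxy-4-phenyl-8-(3-phenylpropanoyl)chroman-2-one, via bis(dibromoboryl) aryl ether 9 (not isolated)
Conditions: BBr3 (5 equiv), CH2Cl2, −78 → 0 °C; then ice-water
Reagents that add atoms: none
Why: Lewis-acid ether cleavage (BBr3 demethylation): boron coordinates each ether oxygen, bromide attacks the methyl group and the aryloxyboranes are hydrolysed on quench; the C7 ether is cleaved with chelation help from the C8 ketone, the aryl lactone and the ketone should tolerate the cold conditions, and a cold non-basic work-up keeps the lactone closed so that neither the acyl position nor C4 can scramble.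

Compound list
1 | 2-bromo-3,5-dimethoxybenzaldehyde | O=Cc1cc(OC)cc(OC)c1Br | starting material
2 | 4,4,5,5-tetramethyl-2-(1-phenylvinyl)-1,3,2-dioxaborolane | C=C(c1ccccc1)B1OC(C)(C)C(C)(C)O1 | starting material
3 | 3,5-dimethoxy-2-(1-phenylvinyl)benzaldehyde | O=Cc1cc(OC)cc(OC)c1C(=C)c1ccccc1 | intermediate
4 | (S)-4,6-dimethoxy-3-phenylindan-1-one (2,3-dihydro-1H-inden-1-one; phenyl at C3, methoxy at C4 and C6) | O=C1C[C@@H](c2ccccc2)c2c(OC)cc(OC)cc21 | intermediate
5 | (3S)-1-hydroxy-4,6-dimethoxy-3-phenylindan-1-yl 3-chloroperoxybenzoate (Criegee peroxyhemiketal, both C1 epimers) | OC1(OOC(=O)c2cccc(Cl)c2)C[C@@H](c2ccccc2)c2c(OC)cc(OC)cc21 | intermediate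
6 | (S)-5,7-dimethoxy-4-phenylchroman-2-one (3,4-dihydrocoumarin; phenyl at C4) | O=C1C[C@@H](c2ccccc2)c2c(OC)cc(OC)cc2O1 | intermediate
7 | 3-phenylpropanoyl chloride | O=C(Cl)CCc1ccccc1 | starting material
8 | (S)-5,7-dimethoxy-4-phenyl-8-(3-phenylpropanoyl)chroman-2-one | O=C1C[C@@H](c2ccccc2)c2c(OC)cc(OC)c(C(=O)CCc3ccccc3)c2O1 | intermediate
9 | (S)-5,7-bis(dibromoboryloxy)-4-phenyl-8-(3-phenylpropanoyl)chroman-2-one (C7 O–B chelated to the C8 ketone) | O=C1C[C@@H](c2ccccc2)c2c(OB(Br)Br)cc(OB(Br)Br)c(C(=O)CCc3ccccc3)c2O1 | intermediate
10 | (S)-5,7-dihydroxy-4-phenyl-8-(3-phenylpropanoyl)chroman-2-one (CNP0321593.1) | O=C1C[C@@H](c2ccccc2)c2c(O)cc(O)c(C(=O)CCc3ccccc3)c2O1 | target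

Total step count: 5. Longest linear sequence: 5 steps (1 → 3 → 4 → 6 → 8 → 10).

Steps most likely to fail

Step 3 (oxygen insertion). The C2 methylene may migrate in place of the aryl carbon, which puts the oxygen on the wrong side of the carbonyl. The peracid may also hydroxylate the dialkoxy ring, or peroxide addition to the conjugated ketone may stall. The fallback gives up oxygen insertion and brings O1 in with the arene; it sets out from 7 and rejoins the route at 10. Friedel–Crafts acylation of phloroglucinol with 7 (AlCl3, PhNO2/CH2Cl2) should give 3-phenyl-1-(2,4,6-trihydroxyphenyl)propan-1-one F1. Acid-mediated hydroarylation and lactonisation of F1 with (E)-cinnamic acid (TFA or BF3·OEt2, warm) should then give racemic 5,7-dihydroxy-4-phenyl-8-(3-phenylpropanoyl)chroman-2-one F2. Lactonisation onto the other ortho hydroxyl is a competing process to be removed by chromatography. Preparative chiral HPLC of F2 returns 10.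

Step 2 (hydroacylation). The acyl–rhodium hydride may decarbonylate, hydrometalation of the twisted, doubly ortho-flanked 1,1-diarylethene may be sluggish, or facial discrimination may be weak. The fallback closes the ring from the other side, at C3–C3a; it sets out from 1 and rejoins the route at 4. Addition of (E)-styrylmagnesium bromide to the aldehyde (THF, −78 °C) should give racemic (E)-1-(2-bromo-3,5-dimethoxyphenyl)-3-phenylprop-2-en-1-ol F3. MnO2 oxidation (CH2Cl2, rt) should give (E)-1-(2-bromo-3,5-dimethoxyphenyl)-3-phenylprop-2-en-1-one F4. A Pd-catalysed enantioselective reductive Heck cyclisation of this 2'-bromochalcone should then deliver 4 (Pd(OAc)2, 3,5-Xyl-MeO-BIPHEP of the appropriate handedness, iPr2NEt as base and hydride donor, ethylene glycol or DMF, 100 °C).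

Step 4 (C8 acylation). Attack may occur at C6, the acylium ion may be consumed by cyclisation onto its own phenyl ring, or the Lewis acid may open the lactone. The fallback reverses the order, so that free hydroxyl groups and not ethers direct the acylation; it sets out from 6 and rejoins the route at 10. BBr3 (CH2Cl2, −78 → 0 °C) should give, through (S)-5,7-bis(dibromoboryloxy)-4-phenylchroman-2-one F5 and its hydrolysis on quench, (S)-5,7-dihydroxy-4-phenylchroman-2-one F6. Acylation of F6 with 7 (AlCl3, PhNO2, rt to mild warming) should then give 10; O-acylation followed by Fries-type delivery next to the free C7 hydroxyl, and the behaviour of 5,7-dihydroxycoumarins, point to C8.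

Further compounds
F1 | step 3 | 3-phenyl-1-(2,4,6-trihydroxyphenyl)propan-1-one | O=C(CCc1ccccc1)c1c(O)cc(O)cc1O
F2 | step 3 | racemic 5,7-dihydroxy-4-phenyl-8-(3-phenylpropanoyl)chroman-2-one | O=C1CC(c2ccccc2)c2c(O)cc(O)c(C(=O)CCc3ccccc3)c2O1
F3 | step 2 | (E)-1-(2-bromo-3,5-dimethoxyphenyl)-3-phenylprop-2-en-1-ol (racemic) | OC(/C=C/c1ccccc1)c1cc(OC)cc(OC)c1Br
F4 | step 2 | (E)-1-(2-bromo-3,5-dimethoxyphenyl)-3-phenylprop-2-en-1-one | O=C(/C=C/c1ccccc1)c1cc(OC)cc(OC)c1Br
F5 | step 4 | (S)-5,7-bis(dibromoboryloxy)-4-phenylchroman-2-one | O=C1C[C@@H](c2ccccc2)c2c(OB(Br)Br)cc(OB(Br)Br)cc2O1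
F6 | step 4 | (S)-5,7-dihydroxy-4-phenylchroman-2-one | O=C1C[C@@H](c2ccccc2)c2c(O)cc(O)cc2O1
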